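**Plan**

- Retrosynthesis cuts the gallate ester C3–O bond of the lower unit first, then traces the lower flavan-3-ol back through its 3-ketone and a 3-bromoflav-2-ene to a 3-bromoflavylium salt.
- In that pyran ring (ring C of the lower unit: O1, C2, C3, C4, C4a, C8a), C3 is the only member bonded neither to O1 nor to a benzene ring. Cutting C2–C3 and C3–C4 removes it as a CBr2 unit and leaves the furan ring of a 2-arylbenzofuran with the upper flavan on C5, between two benzyloxy groups.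
- The furan is cut (aryl–alkyne C–C bond and O1–C2 bond) into an ortho-iodophenol and an arylacetylene; the interflavan C4–C6 bond is cut into a C4 cation of benzylated epigallocatechin and phloroglucinol.
- Forward: rings A, B and C of the upper unit come intact from (−)-epigallocatechin; the phloroglucinol ring is attached at C4, its para oxygen is singled out, the furan is closed, expanded to the pyrylium ring, reduced, esterified and debenzylated.
- Stereochemistry: upper C2 and C3 are those of epigallocatechin; upper C4 is set by attack of the arene anti to the 3-benzyloxy and 2-aryl groups (4β); lower C2 and C3 are set together by a Ru-catalysed asymmetric hydrogenation of the epimerising flavan-3-one (2R,3R, cis).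

Key step: step 11

Remark: the target is read as epigallocatechin-(4β→6)-epigallocatechin 3-O-gallate with both flavan units (2R,3R). Because a C4 cation would be expected to attack 3,5-dibenzyloxyphenol ortho as well as para to its hydroxyl, symmetric phloroglucinol is used and its para oxygen is differentiated afterwards.

Abbreviation used in names: "Bn6EGC-4β-yl" is the 3,5,7,3′,4′,5′-hexa-O-benzyl-(2R,3R)-epigallocatechin-4-yl group, bonded through C4 on the face opposite to its 3-benzyloxy and 2-aryl groups (2,3-cis-3,4-trans).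

**Route**

Step 1
Reactants: 1 (−)-epigallocatechin
Product: 2 5,7,3′,4′,5′-penta-O-benzyl-(−)-epigallocatechin (3-OH free)
Conditions: BnBr (5.5 equiv), K2CO3, DMF, 0 °C to rt, argon
Reagents that add atoms: benzyl bromide, BrCc1ccccc1
Why: Williamson etherification of the five phenols under carbonate, a base too weak to alkylate the secondary 3-OH, with air excluded so that the pyrogallol ring is not oxidised and C2 is not epimerised.

Step 2
Reactants: 2 5,7,3′,4′,5′-penta-O-benzyl-(−)-epigallocatechin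
Product: 3 4β-(2-ethoxyethoxy)-5,7,3′,4′,5′-penta-O-benzylepigallocatechin
Conditions: DDQ (2 equiv), 2-ethoxyethanol, CH2Cl2, rt
Reagents that add atoms: 2-ethoxyethanol, CCOCCO
Why: DDQ benzylic oxidation at C4 of the electron-rich ring A and capture of the cation by the alcohol trans to the 3-OH, the standard C4 activation of benzylated flavan-3-ols; the C4 configuration of 3 does not matter because this centre is ionised again in step 4.

Step 3
Reactants: 3 4β-(2-ethoxyethoxy)-5,7,3′,4′,5′-penta-O-benzylepigallocatechin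
Product: 4 4β-(2-ethoxyethoxy)-3,5,7,3′,4′,5′-hexa-O-benzylepigallocatechin
Conditions: NaH, BnBr, Bu4NI (cat.), DMF, 0 °C to rt
Reagents that add atoms: benzyl bromide, BrCc1ccccc1
Why: Williamson etherification of the secondary alkoxide, which protects the 3-oxygen against the carbene of step 11; the C4 ether and the aryl benzyl ethers are stable to NaH and no stereocentre carries an acidic hydrogen.

Step 4
Reactants: 4 4β-(2-ethoxyethoxy)-3,5,7,3′,4′,5′-hexa-O-benzylepigallocatechin; 5 phloroglucinol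
Product: 6 2-(Bn6EGC-4β-yl)benzene-1,3,5-triol
Conditions: phloroglucinol (5 equiv), BF3·OEt2 (0.5 equiv), THF–CH2Cl2, −40 to 0 °C
Reagents that add atoms: none
Why: Friedel–Crafts alkylation of phloroglucinol by the C4 benzylic cation released from the 2-ethoxyethyl ether (the reaction type used for interflavan bonds); the three ring positions of phloroglucinol are equivalent so only one constitution can form, and the arene enters anti to the 3-benzyloxy and 2-aryl groups, which sets C4 as 4β.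

Step 5
Reactants: 6 2-(Bn6EGC-4β-yl)benzene-1,3,5-triol
Product: 7 4-(Bn6EGC-4β-yl)-5-(triisopropylsilyloxy)benzene-1,3-diol (silyl group on the oxygen para to the flavan)
Conditions: TIPSCl (1.05 equiv), imidazole, DMF, −20 °C
Reagents that add atoms: triisopropylsilyl chloride, CC(C)[Si](Cl)(C(C)C)C(C)C
Why: Silylation under steric control, since the hydroxyl para to the flavan lies between two ring hydrogens whereas each of the other two sits next to the bulky flavan-4-yl group, so the hindered chlorosilane should take the para oxygen.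

Step 6
Reactants: 7 4-(Bn6EGC-4β-yl)-5-(triisopropylsilyloxy)benzene-1,3-diol
Product: 8 [3,5-bis(benzyloxy)-4-(Bn6EGC-4β-yl)phenoxy]triisopropylsilane
Conditions: BnBr (2.5 equiv), K2CO3, Bu4NI (cat.), acetone, 50 °C
Reagents that add atoms: benzyl bromide, BrCc1ccccc1
Why: Williamson etherification of the two remaining phenols; the aryl triisopropylsilyl ether is expected to survive anhydrous carbonate.

Step 7
Reactants: 8 [3,5-bis(benzyloxy)-4-(Bn6EGC-4β-yl)phenoxy]triisopropylsilane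
Product: 9 3,5-bis(benzyloxy)-4-(Bn6EGC-4β-yl)phenol
Conditions: Bu4NF, AcOH, THF, 0 °C
Reagents that add atoms: none
Why: Fluoride cleavage of the aryl silyl ether, buffered with acetic acid so that the phenol and not a free phenoxide is released; benzyl ethers are inert.

Step 8
Reactants: 9 3,5-bis(benzyloxy)-4-(Bn6EGC-4β-yl)phenol
Product: 10 3,5-bis(benzyloxy)-2-iodo-4-(Bn6EGC-4β-yl)phenol
Conditions: I2 (1.0 equiv), NaHCO3, THF–H2O, 0 °C
Reagents that add atoms: iodine, II
Why: Electrophilic aromatic iodination of a phenoxide, which reacts with molecular iodine at one of its two equivalent ortho positions (the para position is occupied by the flavan), whereas the fully benzylated rings are not iodinated by iodine without an activator.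

Step 9
Reactants: 11 3,4,5-tris(benzyloxy)benzaldehyde
Product: 12 5-ethynyl-1,2,3-tris(benzyloxy)benzene
Conditions: dimethyl (1-diazo-2-oxopropyl)phosphonate, K2CO3, MeOH–THF, rt
Reagents that add atoms: dimethyl (1-diazo-2-oxopropyl)phosphonate, CC(=O)C(=[N+]=[N-])P(=O)(OC)OC
Why: Seyferth–Gilbert homologation in the Ohira–Bestmann form, which turns a non-enolisable aryl aldehyde into the terminal alkyne in one operation under mild carbonate conditions.

Step 10
Reactants: 10 3,5-bis(benzyloxy)-2-iodo-4-(Bn6EGC-4β-yl)phenol; 12 5-ethynyl-1,2,3-tris(benzyloxy)benzene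
Product: 14 4,6-bis(benzyloxy)-5-(Bn6EGC-4β-yl)-2-[3,4,5-tris(benzyloxy)phenyl]benzofuran, via ortho-alkynylphenol 13 (not isolated)
Conditions: PdCl2(PPh3)2 (5 mol %), CuI (10 mol %), Et3N, DMF, 60 °C, degassed
Reagents that add atoms: none
Why: Sonogashira coupling followed in the same flask by 5-endo-dig attack of the phenoxide on the metal-activated alkyne, the standard one-pot benzofuran synthesis from ortho-iodophenols; degassing suppresses oxidative alkyne dimerisation.

Step 11
Reactants: 14 4,6-bis(benzyloxy)-5-(Bn6EGC-4β-yl)-2-[3,4,5-tris(benzyloxy)phenyl]benzofuran; 15 bromoform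
Product: 17 5,7-bis(benzyloxy)-3-bromo-6-(Bn6EGC-4β-yl)-2-[3,4,5-tris(benzyloxy)phenyl]chromenylium bromide, via dibromocyclopropane 16 (not isolated)
Conditions: CHBr3 (4 equiv), KOtBu (3 equiv, in portions), toluene–hexane, −30 °C to rt; work-up with a little ethereal HBr, salt collected by filtration
Reagents that add atoms: none
Why: KOtBu removes HBr from bromoform by α-elimination, and the electrophilic singlet dibromocarbene adds to the only non-benzenoid π bond of 14, the electron-rich C2=C3 enol ether bond of the furan, to give the cis-fused dibromocyclopropane 16. The bromide lying over the five-membered ring then ionises while the bond shared by the two rings breaks in a disrotatory two-electron electrocyclic opening, assisted by the lone pair of O1 and by the trialkoxyphenyl group on C2, so that the carbene carbon ends as C3 of an aromatic benzopyrylium and keeps one bromine, the other becoming the counter-ion. The closest known reaction type is the Ciamician–Dennstedt dihalocarbene ring expansion of indoles, pyrroles and benzofurans to 3-haloquinolines, 3-halopyridines and 3-halochromenes. The three-membered ring closes by concerted carbene addition, and the six-membered pyrylium ring arises by enlargement of the furan (new bonds C2–C3 and C3–C4), not by cyclisation of a chain. No stereocentre is created, since the two cyclopropane centres of 16 become trigonal again and the three centres of the upper flavan carry no hydrogen that tert-butoxide can remove. The step needs the carbene to choose the furan double bond over eleven benzyl ethers and their benzylic C–H bonds; the enol ether character of that bond, the aromatic stabilisation of every other π system and the low temperature should secure this, while keeping bromoform in excess over the base leaves no alkoxide to add to the cation and the acidic work-up returns any such adduct to the salt.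

Step 12
Reactants: 17 5,7-bis(benzyloxy)-3-bromo-6-(Bn6EGC-4β-yl)-2-[3,4,5-tris(benzyloxy)phenyl]chromenylium bromide
Product: 18 5,7-bis(benzyloxy)-3-bromo-6-(Bn6EGC-4β-yl)-2-[3,4,5-tris(benzyloxy)phenyl]-4H-chromene (3-bromoflav-2-ene)
Conditions: LiAlH4, THF, −78 to −20 °C
Reagents that add atoms: none
Why: Hydride addition to a benzopyrylium cation, for which LiAlH4 in an aprotic medium is the classical reagent giving 4H-flav-2-enes, C4 being the open γ-position while C2 is screened by its aryl group and the adjacent bromine; no stereocentre is formed and the alkenyl bromide should not be reduced at this temperature.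

Step 13
Reactants: 18 5,7-bis(benzyloxy)-3-bromo-6-(Bn6EGC-4β-yl)-2-[3,4,5-tris(benzyloxy)phenyl]-4H-chromene
Product: 20 5,7-bis(benzyloxy)-6-(Bn6EGC-4β-yl)-2-[3,4,5-tris(benzyloxy)phenyl]chroman-3-one (both C2 epimers), via alkenyl pinacolboronate 19 (not isolated)
Conditions: B2pin2, PdCl2(dppf) (5 mol %), KOAc, 1,4-dioxane, 80 °C; then NaBO3·4H2O, THF–H2O, rt
Reagents that add atoms: bis(pinacolato)diboron (boron kept only in 19), CC1(C)OB(OC1(C)C)B1OC(C)(C)C(C)(C)O1; sodium perborate (oxygen of the ketone), [Na+].[O-]B1OO1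
Why: Miyaura borylation of the alkenyl bromide followed by perborate oxidation of the C–B bond gives the enol, which tautomerises to the ketone; C2 becomes a stereocentre without control, which is harmless because it is α to the ketone and is equilibrated in step 14.

Step 14
Reactants: 20 5,7-bis(benzyloxy)-6-(Bn6EGC-4β-yl)-2-[3,4,5-tris(benzyloxy)phenyl]chroman-3-one
Product: 21 (2R,3R)-5,7-bis(benzyloxy)-6-(Bn6EGC-4β-yl)-2-[3,4,5-tris(benzyloxy)phenyl]chroman-3-ol (2,3-cis)
Conditions: RuCl2[(S)-xylbinap][(S)-daipen] (2 mol %), KOtBu (cat.), H2 (10 atm), i-PrOH–toluene, 25 °C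
Reagents that add atoms: none
Why: Noyori asymmetric hydrogenation under dynamic kinetic resolution, in which KOtBu equilibrates the two C2 epimers of 20 through the enolate (C2–H is α to the ketone, benzylic and next to O1) and the chiral ruthenium hydride reduces one epimer from the face that places OH cis to the aryl group, as it does for 2-alkoxy- and 2-alkylcyclohexanones, so that both lower stereocentres (2R,3R) are set by the catalyst; the catalyst antipode is to be confirmed on a simple 2-arylchroman-3-one and the mirror-image complex used if the sense proves opposite.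

Step 15
Reactants: 21 (2R,3R)-5,7-bis(benzyloxy)-6-(Bn6EGC-4β-yl)-2-[3,4,5-tris(benzyloxy)phenyl]chroman-3-ol; 22 3,4,5-tris(benzyloxy)benzoic acid
Product: 23 tetradeca-O-benzyl-epigallocatechin-(4β→6)-epigallocatechin 3-O-gallate
Conditions: DCC, DMAP, CH2Cl2, rt
Reagents that add atoms: none
Why: Steglich esterification (carbodiimide activation with DMAP acyl transfer) of the axial 3-OH, as used for 3-O-galloylation of benzylated 2,3-cis-flavan-3-ols; no stereocentre is touched.

Step 16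
Reactants: 23 tetradeca-O-benzyl-epigallocatechin-(4β→6)-epigallocatechin 3-O-gallate
Product: 24 epigallocatechin-(4β→6)-epigallocatechin 3-O-gallate (CNP0204196.2)
Conditions: H2 (1 atm), Pd(OH)2/C, THF–MeOH–H2O, rt
Reagents that add atoms: none
Why: Catalytic hydrogenolysis of all fourteen benzyl ethers under neutral conditions, the usual last step for polyphenolic flavan-3-ol esters; the gallate ester, the interflavan bond and the benzylic C2–O1 bonds are expected to survive if the reaction is stopped at full debenzylation.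

**Compound list**

1 | (−)-epigallocatechin | O[C@@H]1Cc2c(O)cc(O)cc2O[C@@H]1c1cc(O)c(O)c(O)c1 | starting material
2 | 5,7,3′,4′,5′-penta-O-benzyl-(−)-epigallocatechin | O[C@@H]1Cc2c(OCc9ccccc9)cc(OCc9ccccc9)cc2O[C@@H]1c1cc(OCc9ccccc9)c(OCc9ccccc9)c(OCc9ccccc9)c1 | intermediate
3 | 4β-(2-ethoxyethoxy)-5,7,3′,4′,5′-penta-O-benzylepigallocatechin | CCOCCO[C@H]3c4c(OCc9ccccc9)cc(OCc9ccccc9)cc4O[C@H](c5cc(OCc9ccccc9)c(OCc9ccccc9)c(OCc9ccccc9)c5)[C@@H]3O | intermediate
4 | 4β-(2-ethoxyethoxy)-3,5,7,3′,4′,5′-hexa-O-benzylepigallocatechin | CCOCCO[C@H]3c4c(OCc9ccccc9)cc(OCc9ccccc9)cc4O[C@H](c5cc(OCc9ccccc9)c(OCc9ccccc9)c(OCc9ccccc9)c5)[C@@H]3OCc9ccccc9 | intermediate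
5 | phloroglucinol | Oc1cc(O)cc(O)c1 | starting material
6 | 2-(Bn6EGC-4β-yl)benzene-1,3,5-triol | Oc1cc(O)c([C@H]3c4c(OCc9ccccc9)cc(OCc9ccccc9)cc4O[C@H](c5cc(OCc9ccccc9)c(OCc9ccccc9)c(OCc9ccccc9)c5)[C@@H]3OCc9ccccc9)c(O)c1 | intermediate
7 | 4-(Bn6EGC-4β-yl)-5-(triisopropylsilyloxy)benzene-1,3-diol | CC(C)[Si](C(C)C)(C(C)C)Oc1cc(O)c([C@H]3c4c(OCc9ccccc9)cc(OCc9ccccc9)cc4O[C@H](c5cc(OCc9ccccc9)c(OCc9ccccc9)c(OCc9ccccc9)c5)[C@@H]3OCc9ccccc9)c(O)c1 | intermediate
8 | [3,5-bis(benzyloxy)-4-(Bn6EGC-4β-yl)phenoxy]triisopropylsilane | CC(C)[Si](C(C)C)(C(C)C)Oc1cc(OCc9ccccc9)c([C@H]3c4c(OCc9ccccc9)cc(OCc9ccccc9)cc4O[C@H](c5cc(OCc9ccccc9)c(OCc9ccccc9)c(OCc9ccccc9)c5)[C@@H]3OCc9ccccc9)c(OCc9ccccc9)c1 | intermediate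
9 | 3,5-bis(benzyloxy)-4-(Bn6EGC-4β-yl)phenol | Oc1cc(OCc9ccccc9)c([C@H]3c4c(OCc9ccccc9)cc(OCc9ccccc9)cc4O[C@H](c5cc(OCc9ccccc9)c(OCc9ccccc9)c(OCc9ccccc9)c5)[C@@H]3OCc9ccccc9)c(OCc9ccccc9)c1 | intermediate
10 | 3,5-bis(benzyloxy)-2-iodo-4-(Bn6EGC-4β-yl)phenol | Oc1cc(OCc9ccccc9)c([C@H]3c4c(OCc9ccccc9)cc(OCc9ccccc9)cc4O[C@H](c5cc(OCc9ccccc9)c(OCc9ccccc9)c(OCc9ccccc9)c5)[C@@H]3OCc9ccccc9)c(OCc9ccccc9)c1I | intermediate
11 | 3,4,5-tris(benzyloxy)benzaldehyde | O=Cc1cc(OCc2ccccc2)c(OCc2ccccc2)c(OCc2ccccc2)c1 | starting material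
12 | 5-ethynyl-1,2,3-tris(benzyloxy)benzene | C#Cc1cc(OCc2ccccc2)c(OCc2ccccc2)c(OCc2ccccc2)c1 | intermediate
13 | 3,5-bis(benzyloxy)-4-(Bn6EGC-4β-yl)-2-{[3,4,5-tris(benzyloxy)phenyl]ethynyl}phenol | Oc1cc(OCc9ccccc9)c([C@H]3c4c(OCc9ccccc9)cc(OCc9ccccc9)cc4O[C@H](c5cc(OCc9ccccc9)c(OCc9ccccc9)c(OCc9ccccc9)c5)[C@@H]3OCc9ccccc9)c(OCc9ccccc9)c1C#Cc5cc(OCc9ccccc9)c(OCc9ccccc9)c(OCc9ccccc9)c5 | intermediate
14 | 4,6-bis(benzyloxy)-5-(Bn6EGC-4β-yl)-2-[3,4,5-tris(benzyloxy)phenyl]benzofuran | c1(-c5cc(OCc9ccccc9)c(OCc9ccccc9)c(OCc9ccccc9)c5)cc2c(OCc9ccccc9)c([C@H]3c4c(OCc9ccccc9)cc(OCc9ccccc9)cc4O[C@H](c5cc(OCc9ccccc9)c(OCc9ccccc9)c(OCc9ccccc9)c5)[C@@H]3OCc9ccccc9)c(OCc9ccccc9)cc2o1 | intermediate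
15 | bromoform | BrC(Br)Br | starting material
16 | 4,6-bis(benzyloxy)-1,1-dibromo-5-(Bn6EGC-4β-yl)-1a-[3,4,5-tris(benzyloxy)phenyl]-1a,6b-dihydro-1H-cyclopropa[b]benzofuran (cis-fused, both diastereomers) | BrC1(Br)C2c6c(OCc9ccccc9)c([C@H]3c4c(OCc9ccccc9)cc(OCc9ccccc9)cc4O[C@H](c5cc(OCc9ccccc9)c(OCc9ccccc9)c(OCc9ccccc9)c5)[C@@H]3OCc9ccccc9)c(OCc9ccccc9)cc6OC12c5cc(OCc9ccccc9)c(OCc9ccccc9)c(OCc9ccccc9)c5 | intermediate
17 | 5,7-bis(benzyloxy)-3-bromo-6-(Bn6EGC-4β-yl)-2-[3,4,5-tris(benzyloxy)phenyl]chromenylium bromide | Brc1cc2c(OCc9ccccc9)c([C@H]3c4c(OCc9ccccc9)cc(OCc9ccccc9)cc4O[C@H](c5cc(OCc9ccccc9)c(OCc9ccccc9)c(OCc9ccccc9)c5)[C@@H]3OCc9ccccc9)c(OCc9ccccc9)cc2[o+]c1-c5cc(OCc9ccccc9)c(OCc9ccccc9)c(OCc9ccccc9)c5.[Br-] | intermediate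
18 | 5,7-bis(benzyloxy)-3-bromo-6-(Bn6EGC-4β-yl)-2-[3,4,5-tris(benzyloxy)phenyl]-4H-chromene | BrC1=C(c5cc(OCc9ccccc9)c(OCc9ccccc9)c(OCc9ccccc9)c5)Oc2cc(OCc9ccccc9)c([C@H]3c4c(OCc9ccccc9)cc(OCc9ccccc9)cc4O[C@H](c5cc(OCc9ccccc9)c(OCc9ccccc9)c(OCc9ccccc9)c5)[C@@H]3OCc9ccccc9)c(OCc9ccccc9)c2C1 | intermediate
19 | 2-{5,7-bis(benzyloxy)-6-(Bn6EGC-4β-yl)-2-[3,4,5-tris(benzyloxy)phenyl]-4H-chromen-3-yl}-4,4,5,5-tetramethyl-1,3,2-dioxaborolane | CC7(C)OB(OC7(C)C)C1=C(c5cc(OCc9ccccc9)c(OCc9ccccc9)c(OCc9ccccc9)c5)Oc2cc(OCc9ccccc9)c([C@H]3c4c(OCc9ccccc9)cc(OCc9ccccc9)cc4O[C@H](c5cc(OCc9ccccc9)c(OCc9ccccc9)c(OCc9ccccc9)c5)[C@@H]3OCc9ccccc9)c(OCc9ccccc9)c2C1 | intermediate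
20 | 5,7-bis(benzyloxy)-6-(Bn6EGC-4β-yl)-2-[3,4,5-tris(benzyloxy)phenyl]chroman-3-one (both C2 epimers) | O=C1Cc2c(OCc9ccccc9)c([C@H]3c4c(OCc9ccccc9)cc(OCc9ccccc9)cc4O[C@H](c5cc(OCc9ccccc9)c(OCc9ccccc9)c(OCc9ccccc9)c5)[C@@H]3OCc9ccccc9)c(OCc9ccccc9)cc2OC1c5cc(OCc9ccccc9)c(OCc9ccccc9)c(OCc9ccccc9)c5 | intermediate
21 | (2R,3R)-5,7-bis(benzyloxy)-6-(Bn6EGC-4β-yl)-2-[3,4,5-tris(benzyloxy)phenyl]chroman-3-ol | O[C@@H]1Cc2c(OCc9ccccc9)c([C@H]3c4c(OCc9ccccc9)cc(OCc9ccccc9)cc4O[C@H](c5cc(OCc9ccccc9)c(OCc9ccccc9)c(OCc9ccccc9)c5)[C@@H]3OCc9ccccc9)c(OCc9ccccc9)cc2O[C@@H]1c5cc(OCc9ccccc9)c(OCc9ccccc9)c(OCc9ccccc9)c5 | intermediate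
22 | 3,4,5-tris(benzyloxy)benzoic acid | OC(=O)c1cc(OCc2ccccc2)c(OCc2ccccc2)c(OCc2ccccc2)c1 | starting material
23 | tetradeca-O-benzyl-epigallocatechin-(4β→6)-epigallocatechin 3-O-gallate | O=C(O[C@@H]1Cc2c(OCc9ccccc9)c([C@H]3c4c(OCc9ccccc9)cc(OCc9ccccc9)cc4O[C@H](c5cc(OCc9ccccc9)c(OCc9ccccc9)c(OCc9ccccc9)c5)[C@@H]3OCc9ccccc9)c(OCc9ccccc9)cc2O[C@@H]1c5cc(OCc9ccccc9)c(OCc9ccccc9)c(OCc9ccccc9)c5)c6cc(OCc9ccccc9)c(OCc9ccccc9)c(OCc9ccccc9)c6 | intermediate
24 | epigallocatechin-(4β→6)-epigallocatechin 3-O-gallate (CNP0204196.2) | O=C(O[C@@H]1Cc2c(cc(O)c([C@H]3c4c(O)cc(O)cc4O[C@H](c4cc(O)c(O)c(O)c4)[C@@H]3O)c2O)O[C@@H]1c1cc(O)c(O)c(O)c1)c1cc(O)c(O)c(O)c1 | target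

**Step count and risks**

Total steps: 16. Longest linear sequence: 15 steps (steps 1–8 and 10–16, from (−)-epigallocatechin); step 9 is a one-step side branch.

Steps most likely to fail:

1. Step 11. The carbene may insert into benzylic C–H bonds or be consumed by tert-butanol faster than it adds to the hindered furan bond, and the cation may be intercepted by alkoxide. The fallback sets out from phenol 9 and builds the pyrylium ring by acid condensation instead of ring enlargement. Ortho-formylation of 9 with MgCl2, Et3N and paraformaldehyde in MeCN should give the salicylaldehyde F1. Condensation of F1 with the separately prepared ω-acetoxyacetophenone F2 under dry HCl in EtOAc at 0 °C (Robinson flavylium synthesis) should give the 3-acetoxyflavylium chloride F3. NaBH4 should add hydride at C4 to give the enol acetate F4, and K2CO3 in MeOH–THF should cleave it to ketone 20, where the route is rejoined.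

2. Step 13. Oxidative addition into the hindered, electron-rich tetrasubstituted alkenyl bromide may be slow, and protodeboronation or hydrolytic opening of the enol ether may compete during the oxidation. The fallback sets out from 18 and uses an organolithium instead of a palladium-catalysed borylation. Bromine–lithium exchange with t-BuLi in THF–Et2O at −100 °C should give the vinyllithium F5, which is oxygenated with bis(trimethylsilyl) peroxide to the trimethylsilyl enol ether F6. K2CO3 in MeOH should then release ketone 20, where the route is rejoined.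

3. Step 14. Catalyst control over the face of a hindered ketone with no aryl group on the carbonyl carbon may be insufficient, turnover may be slow, and the enolisable ketone may degrade under base. The fallback sets out from 20 and replaces catalyst control by substrate control and separation. Reduction with LiBH(s-Bu)3 in THF at −78 °C delivers hydride anti to the C2 aryl group and should give only 2,3-cis alcohols, namely 21 and the (2S,3S) lower-unit diastereomer F7. These differ as diastereomers because of the upper flavan and should be separable by chromatography. F7 is returned to 20 by Dess–Martin oxidation and base equilibration; the route is rejoined at 21.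

Further compounds
F1 | step 11 | 4,6-bis(benzyloxy)-5-(Bn6EGC-4β-yl)-2-hydroxybenzaldehyde | O=Cc1c(O)cc(OCc9ccccc9)c([C@H]3c4c(OCc9ccccc9)cc(OCc9ccccc9)cc4O[C@H](c5cc(OCc9ccccc9)c(OCc9ccccc9)c(OCc9ccccc9)c5)[C@@H]3OCc9ccccc9)c1OCc9ccccc9
F2 | step 11 | 2-acetoxy-1-[3,4,5-tris(benzyloxy)phenyl]ethan-1-one | CC(=O)OCC(=O)c1cc(OCc2ccccc2)c(OCc2ccccc2)c(OCc2ccccc2)c1
F3 | step 11 | 3-acetoxy-5,7-bis(benzyloxy)-6-(Bn6EGC-4β-yl)-2-[3,4,5-tris(benzyloxy)phenyl]chromenylium chloride | CC(=O)Oc1cc2c(OCc9ccccc9)c([C@H]3c4c(OCc9ccccc9)cc(OCc9ccccc9)cc4O[C@H](c5cc(OCc9ccccc9)c(OCc9ccccc9)c(OCc9ccccc9)c5)[C@@H]3OCc9ccccc9)c(OCc9ccccc9)cc2[o+]c1-c5cc(OCc9ccccc9)c(OCc9ccccc9)c(OCc9ccccc9)c5.[Cl-]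
F4 | step 11 | 5,7-bis(benzyloxy)-6-(Bn6EGC-4β-yl)-2-[3,4,5-tris(benzyloxy)phenyl]-4H-chromen-3-yl acetate | CC(=O)OC1=C(c5cc(OCc9ccccc9)c(OCc9ccccc9)c(OCc9ccccc9)c5)Oc2cc(OCc9ccccc9)c([C@H]3c4c(OCc9ccccc9)cc(OCc9ccccc9)cc4O[C@H](c5cc(OCc9ccccc9)c(OCc9ccccc9)c(OCc9ccccc9)c5)[C@@H]3OCc9ccccc9)c(OCc9ccccc9)c2C1
F5 | step 13 | {5,7-bis(benzyloxy)-6-(Bn6EGC-4β-yl)-2-[3,4,5-tris(benzyloxy)phenyl]-4H-chromen-3-yl}lithium | [Li]C1=C(c5cc(OCc9ccccc9)c(OCc9ccccc9)c(OCc9ccccc9)c5)Oc2cc(OCc9ccccc9)c([C@H]3c4c(OCc9ccccc9)cc(OCc9ccccc9)cc4O[C@H](c5cc(OCc9ccccc9)c(OCc9ccccc9)c(OCc9ccccc9)c5)[C@@H]3OCc9ccccc9)c(OCc9ccccc9)c2C1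
F6 | step 13 | {5,7-bis(benzyloxy)-6-(Bn6EGC-4β-yl)-2-[3,4,5-tris(benzyloxy)phenyl]-4H-chromen-3-yloxy}trimethylsilane | C[Si](C)(C)OC1=C(c5cc(OCc9ccccc9)c(OCc9ccccc9)c(OCc9ccccc9)c5)Oc2cc(OCc9ccccc9)c([C@H]3c4c(OCc9ccccc9)cc(OCc9ccccc9)cc4O[C@H](c5cc(OCc9ccccc9)c(OCc9ccccc9)c(OCc9ccccc9)c5)[C@@H]3OCc9ccccc9)c(OCc9ccccc9)c2C1
F7 | step 14 | (2S,3S)-5,7-bis(benzyloxy)-6-(Bn6EGC-4β-yl)-2-[3,4,5-tris(benzyloxy)phenyl]chroman-3-ol | O[C@H]1Cc2c(OCc9ccccc9)c([C@H]3c4c(OCc9ccccc9)cc(OCc9ccccc9)cc4O[C@H](c5cc(OCc9ccccc9)c(OCc9ccccc9)c(OCc9ccccc9)c5)[C@@H]3OCc9ccccc9)c(OCc9ccccc9)cc2O[C@H]1c5cc(OCc9ccccc9)c(OCc9ccccc9)c(OCc9ccccc9)c5
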